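## Retrosynthetic overview

1. Target 13 ← hydrogenolysis of its tri-O-benzyl ether 12 ← Felkin/β-chelate addition of an aryl Grignard to oxolane aldehyde 10, which sets the carbinol centre.
2. 10 ← oxidative cleavage of the propenyl group of 9 ← O-benzylation of 8 ← DDQ benzylic oxidation/5-exo O-cyclisation of diol 7. This is the only ring formed, and it sets C2.
3. 7 ← LiAlH4 reduction of acid 6 ← Ireland–Claisen [3,3] rearrangement of allylic ester 5. This makes the C3–C4 bond and both ring stereocentres by 1,3-chirality transfer from the (S)-carbinol.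
4. 5 ← esterification of acid 4 with allylic alcohol 3 ← cross-metathesis of (S)-but-3-en-2-ol (1) with allyl benzoate (2).

Assumptions: 1 (enantiopure), 2, 4 and 11 are purchased; 4 and 11 are otherwise one step each from dihydroferulic acid and 4-bromoguaiacol (BnBr, K2CO3). Oxolane numbering used below: O1, C2 (aryl), C3 (CH2OH), C4 (carbinol-bearing), C5 (CH2). The target is (2S,3R,4R) with an (R)-carbinol.

## Route

**Step 1**
Reactants: 1 (S)-but-3-en-2-ol; 2 allyl benzoate
Product: 3 (2E,4S)-4-hydroxypent-2-en-1-yl benzoate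
Conditions: Hoveyda–Grubbs II (3 mol%), 2 (3 equiv), CH2Cl2, 40 °C
Reagents that add atoms: none (both partners are listed reactants)
Why: Olefin cross-metathesis of a secondary allylic alcohol with an excess of a simple allyl ester gives the E-disubstituted alkene selectively and does not touch the purchased carbinol centre.

**Step 2**
Reactants: 3; 4 3-[4-(benzyloxy)-3-methoxyphenyl]propanoic acid
Product: 5 (2S,3E)-5-(benzoyloxy)pent-3-en-2-yl 3-[4-(benzyloxy)-3-methoxyphenyl]propanoate
Conditions: DCC, DMAP (cat.), CH2Cl2, 0 °C → rt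
Reagents that add atoms: none
Why: Steglich esterification acylates the secondary allylic alcohol under neutral conditions with retention at the carbinol.

**Step 3**
Reactants: 5
Product: 6 (2R,3R,4E)-3-[(benzoyloxy)methyl]-2-[4-(benzyloxy)-3-methoxybenzyl]hex-4-enoic acid
Conditions: LDA, TMSCl/Et3N, THF, −78 °C → rt, then 50 °C; aq. HCl
Reagents that add atoms: none
Why: Ireland–Claisen rearrangement: LDA/THF gives the kinetic E(O)-enolate (ArCH2 cis to the allyl oxygen), and the chair transition state with the carbinol methyl equatorial transfers the (S)-centre to the anti (2R,3R) pair and an E-propenyl group; the benzoate has no α-hydrogens and is inert.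

**Step 4**
Reactants: 6
Product: 7 (2R,3R)-2-[4-(benzyloxy)-3-methoxybenzyl]-3-[(E)-prop-1-en-1-yl]butane-1,4-diol
Conditions: LiAlH4, THF, 0 °C → rt
Reagents that add atoms: none
Why: Hydride reduction converts the acid to CH2OH and cleaves the benzoate in the same operation, leaving the alkene, aryl benzyl ether and both stereocentres unchanged.

**Step 5**
Reactants: 7
Product: 8 {(2S,3R,4R)-2-[4-(benzyloxy)-3-methoxyphenyl]-4-[(E)-prop-1-en-1-yl]oxolan-3-yl}methanol
Conditions: DDQ (1.2 equiv), CH2Cl2 (dry), 0 °C → rt
Reagents that add atoms: none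
Why: DDQ benzylic hydride abstraction gives a p-alkoxybenzyl (quinone-methide-type) cation that is trapped 5-exo by the CH2OH on the propenyl-bearing carbon (the other CH2OH could only give an oxetane), and the aryl group ends trans to both ring substituents, giving 2S.

**Step 6**
Reactants: 8
Product: 9 (2S,3R,4R)-2-[4-(benzyloxy)-3-methoxyphenyl]-3-[(benzyloxy)methyl]-4-[(E)-prop-1-en-1-yl]oxolane
Conditions: NaH, BnBr, Bu4NI (cat.), THF, 0 °C → rt
Reagents that add atoms: benzyl bromide, BrCc1ccccc1
Why: Williamson etherification caps the primary alcohol so that it cannot form a lactol or a magnesium alkoxide chelate in step 8.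

**Step 7**
Reactants: 9
Product: 10 (3R,4R,5S)-5-[4-(benzyloxy)-3-methoxyphenyl]-4-[(benzyloxy)methyl]oxolane-3-carbaldehyde
Conditions: OsO4 (cat.), NaIO4, 2,6-lutidine, dioxane–H2O, rt; used crude
Reagents that add atoms: osmium tetroxide, O=[Os](=O)(=O)=O, and sodium periodate, [Na+].[O-]I(=O)(=O)=O (source of the aldehyde oxygen)
Why: Lemieux–Johnson cleavage removes the propenyl carbons without attacking the electron-rich arenes (ozone would), and the lutidine buffer limits epimerisation of the cis-aldehyde.

**Step 8**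
Reactants: 10; 11 1-(benzyloxy)-4-bromo-2-methoxybenzene (as its Grignard reagent)
Product: 12 (R)-[4-(benzyloxy)-3-methoxyphenyl]{(3R,4R,5S)-5-[4-(benzyloxy)-3-methoxyphenyl]-4-[(benzyloxy)methyl]oxolan-3-yl}methanol
Conditions: 11, Mg, THF; then 10, THF, −78 °C
Reagents that add atoms: none beyond the listed reactants
Why: Grignard addition under Felkin–Anh control (aryl enters anti to the more substituted ring carbon carrying the cis CH2OBn), reinforced by β-chelation of Mg between the carbonyl and the ring oxygen, gives the (R)-carbinol.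

**Step 9**
Reactants: 12
Product: 13 target
Conditions: H2 (1 atm), 10% Pd/C, EtOAc–EtOH, rt
Reagents that add atoms: none
Why: Hydrogenolysis removes the two aryl benzyl ethers and the primary alkyl benzyl ether under neutral, acid-free conditions, with no stereocentre involved.

## Compound list

1 | (S)-but-3-en-2-ol | C[C@H](O)C=C | starting material
2 | allyl benzoate | C=CCOC(=O)c1ccccc1 | starting material
3 | (2E,4S)-4-hydroxypent-2-en-1-yl benzoate | C[C@H](O)/C=C/COC(=O)c1ccccc1 | intermediate
4 | 3-[4-(benzyloxy)-3-methoxyphenyl]propanoic acid | COc1cc(CCC(O)=O)ccc1OCc1ccccc1 | starting material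
5 | (2S,3E)-5-(benzoyloxy)pent-3-en-2-yl 3-[4-(benzyloxy)-3-methoxyphenyl]propanoate | C[C@H](OC(=O)CCc1ccc(OCc2ccccc2)c(OC)c1)/C=C/COC(=O)c1ccccc1 | intermediate
6 | (2R,3R,4E)-3-[(benzoyloxy)methyl]-2-[4-(benzyloxy)-3-methoxybenzyl]hex-4-enoic acid | OC(=O)[C@H](Cc1ccc(OCc2ccccc2)c(OC)c1)[C@H](COC(=O)c1ccccc1)/C=C/C | intermediate
7 | (2R,3R)-2-[4-(benzyloxy)-3-methoxybenzyl]-3-[(E)-prop-1-en-1-yl]butane-1,4-diol | OC[C@H](Cc1ccc(OCc2ccccc2)c(OC)c1)[C@H](CO)/C=C/C | intermediate
8 | {(2S,3R,4R)-2-[4-(benzyloxy)-3-methoxyphenyl]-4-[(E)-prop-1-en-1-yl]oxolan-3-yl}methanol | COc1cc([C@H]2OC[C@H](/C=C/C)[C@@H]2CO)ccc1OCc1ccccc1 | intermediate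
9 | (2S,3R,4R)-2-[4-(benzyloxy)-3-methoxyphenyl]-3-[(benzyloxy)methyl]-4-[(E)-prop-1-en-1-yl]oxolane | COc1cc([C@H]2OC[C@H](/C=C/C)[C@@H]2COCc2ccccc2)ccc1OCc1ccccc1 | intermediate
10 | (3R,4R,5S)-5-[4-(benzyloxy)-3-methoxyphenyl]-4-[(benzyloxy)methyl]oxolane-3-carbaldehyde | COc1cc([C@H]2OC[C@H](C=O)[C@@H]2COCc2ccccc2)ccc1OCc1ccccc1 | intermediate
11 | 1-(benzyloxy)-4-bromo-2-methoxybenzene | COc1cc(Br)ccc1OCc1ccccc1 | starting material
12 | (R)-[4-(benzyloxy)-3-methoxyphenyl]{(3R,4R,5S)-5-[4-(benzyloxy)-3-methoxyphenyl]-4-[(benzyloxy)methyl]oxolan-3-yl}methanol | COc1cc([C@H]2OC[C@H]([C@@H](O)c3ccc(OCc4ccccc4)c(OC)c3)[C@@H]2COCc2ccccc2)ccc1OCc1ccccc1 | intermediate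
13 | target | COc1cc([C@H]2OC[C@H]([C@@H](O)c3ccc(O)c(OC)c3)[C@@H]2CO)ccc1O | target

## Summary

Total steps: 9. Longest linear sequence: 9 (1 → 13).

Steps most likely to fail:

1. **Step 8** (facial selectivity of the aryl addition, and the epimerisable cis-aldehyde). Fallback: reverse the order at the carbinol. Leave 8 unprotected, cleave it to the bicyclic lactol, oxidise to the γ-lactone (Ag2CO3/Celite), add the aryllithium at −78 °C to give the aryl ketone/hemiketal, then reduce with hydride. With the ketone held by the neighbouring alkoxide, exo delivery of hydride gives the same (R)-carbinol.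
2. **Step 5** (over-oxidation of the 2-aryloxolane benzylic C–H, or slow hydride abstraction). Fallback: change the mechanism to phenol oxidation. Carry the phenol of 4 as a pivalate (cleaved in step 4), generate the p-quinone methide from the free phenol with Ag2O, let the same CH2OH trap it, then silylate.
3. **Step 9** (hydrogenolysis of the electron-rich benzylic C–OH or C2–O bonds). Fallback: replace all benzyl groups with TBS ethers on both phenols and the CH2OH, and finish with TBAF. This pairs with the quinone-methide ring closure in fallback 2, because an aryl silyl ether is a poorer donor for DDQ.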